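## The problem

Target 25 is a tetracyclic cage. A hydroquinone (ring A) is fused through two adjacent carbons to a bicyclo[3.2.1]octene whose bridgeheads are the quaternary carbon Cb and the benzylic methine Cc. The one-carbon bridge is the prenyl-bearing quaternary carbon Ca, and the three-carbon bridge Cd(H2)–Ce(CH3)=Cf(H) completes the methylcyclohexene (ring C). The five-membered ring through Ca, Cb, Cc and the two arene carbons is ring D. A cyclohex-2-ene-1,4-dione (ring B: Ca, carbonyl B1, B2=B3, carbonyl B4, Cb) is fused on the Ca–Cb bond; the same letters are used for the corresponding atoms of every intermediate.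

Ca and Cb are adjacent quaternary carbons and every bond around the Ca–Cb–Cc array is congested. Of the three stereocentres, Cb and Cc are tied to each other by the bridge. The open questions are therefore the orientation of Ca (prenyl over ring C, B1 over ring A) and the absolute configuration, so Ca should be set first and then direct Cc and Cb.

The hydroquinone is oxidised by air and by most oxidants, the enedione is a Michael acceptor and is easily reduced, and the prenyl group and the ring-C alkene tolerate neither strong acid nor electrophilic oxidants. The ring-C double bond must also be placed on the Cc side (Ce=Cf) and not on the Cb side.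

The feature that opens the structure is that ring A touches the cage only through two adjacent carbons, one bonded to Cb and one to Cc. If Ce is read as a ketone, Cb and Cc are the two β-carbons of a cross-conjugated cyclohexadienone with Ca as its 4-position, and ring A at the oxidation level of cyclohexane-1,4-dione 13 is a vicinal bis-nucleophile for both.

## Retrosynthesis

**Ring A unmasked last (25 ⇐ 24 ⇐ 23).** No skeletal bond is cut; the two phenolic O–H bonds are traced back to O–CH3. A free hydroquinone would not survive the enolate, organometallic and oxidative steps before it, whereas methyl ethers are inert to all of them. Release through quinone 24 and mild reduction avoids the Lewis acids that would attack the prenyl group. The forward step must oxidise only ring A and then reduce only the benzoquinone, not the ring-B enedione.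

**Ring B oxidation level (23 ⇐ 22 ⇐ 21 ⇐ 20).** Again no carbon–carbon bond is cut; the two carbonyls and the B2=B3 double bond go back to two silyl-protected secondary alcohols. An enedione cannot be carried through base and organometallic chemistry, while two silyl ethers can, and one fluoride treatment releases both. In diketone 22 only B2 and B3 carry enolisable hydrogens, so the dehydrogenation has a single possible outcome.

**Methyl alkene (20 ⇐ 19 ⇐ 18).** The Ce–CH3 bond is cut, leading to enol triflate 19 and the bridge ketone 18. Methyl addition followed by dehydration would give mixtures of three alkenes; the triflate fixes the double bond where the enolate was formed. The forward step needs kinetic deprotonation at Cf (beside the methine Cc) in preference to Cd (beside the quaternary Cb).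

**Ring A to the dione level (18 ⇐ 17 ⇐ 16 ⇐ 15).** No skeletal bond is cut, but the change is the one that reveals the strategy. In 15 the two ring-A carbons bonded to Cb and Cc are α-carbons of two ketones. The forward dehydrogenation is intrinsically selective: the ketone at Ce cannot be dehydrogenated, since Cb has no hydrogen and a double bond to Cc would lie at a bridgehead.

**Key disconnection (15 ⇐ 12 + 13).** The bonds Cc–ring A and Cb–ring A are cut together, which opens ring D and removes ring A as the symmetric commodity 13. The neighbouring cuts (Ca–Cb, Ca–Cc, or the ring-B bonds) each leave a quaternary centre or a ring of the cage to be made later. This cut leaves dienone 12, a bicycle whose only controlling stereocentre is Ca, and it removes four stereocentres and the bond that makes Cb quaternary. The forward reaction is a double conjugate addition that must go to Cc first and then close a five-membered ring onto Cb.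

**Dienone (12 ⇐ 11 ⇐ 10 ⇐ 9 ⇐ 8 ⇐ 7 ⇐ 6).** The Cf=Cc double bond comes from dehydrogenation of enone 10. The B4 oxygen comes from γ-oxidation of the extended dienol ether 8, and the B1 oxygen from reduction of the saturated ketone of 6. B4 has to be oxidised now, while it is the γ-position of an enone; after the key step it is an unactivated methylene beside a quaternary carbon. B1 is reduced, not ketalised, so that no axial oxygen lies on the face of Cb that the nucleophile must reach. The forward oxidation must prefer the dienol ether to the prenyl double bond.

**Bicyclic enedione (6 ⇐ 5 ⇐ 3 + 4; 3 ⇐ 1 + 2).** The Robinson annulation retron cuts Cb=Cd (aldol condensation) and Ca–Cc (Michael addition to 4), and the prenyl–Ca bond is cut to 1 and 2. Everything is reduced to four bulk chemicals. The absolute configuration at Ca is asked of a chiral amino-acid catalyst that distinguishes the two enantiotopic ring carbonyls of 5.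

## Roads not taken

**Alternative 1: indenone Diels–Alder for ring B.**
- Cut: the ring-B bonds Ca–B1 and Cb–B4.
- Forward step: the 2-prenylindenone A1 adds the 1,4-diacetoxydiene A2 across its Ca=Cb double bond to give the endo, cis-fused hydrofluorenone A3.
- Merits: the arene is present from the start, so nothing corresponds to the aromatisation, protection and late ring-B oxidation of the chosen plan (steps 8, 9 and 12–14). Ring B arrives with both oxygens and its double bond, and the cycloaddition class is established. In these respects this road is better.
- Weak points: in A3 ring C does not exist, Cb is still a tertiary CH and the future Cc is a carbonyl carbon. Cb would have to be alkylated beside the quaternary Ca, the three-carbon bridge closed onto the indanone carbonyl, a tertiary benzylic oxygen removed at a bridgehead and the alkene placed. A1 is prone to dimerise, A2 is a sluggish diene, and the absolute configuration would need a chiral Lewis acid on a trisubstituted dienophile or a resolution.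
- Comparison: the chosen plan sets against the better precedent a key step that closes ring D, forms both arene-to-cage bonds and fixes the Ca/Cb/Cc triad in one operation, on a dienone whose configuration comes from a catalytic annulation.

**Alternative 2: nitroalkene double Michael annulation.**
- Cut: Ca–Cb and the ring-B bond B3–B4.
- Forward step: the Ca enolate of the open precursor A4 adds to the nitroalkene carbon (Cb), closing ring D. The nitronate carbon (B4) then adds to the β-methoxy enone with loss of methoxide, closing ring B to give A5.
- Merits: the hindered Ca–Cb bond is formed intramolecularly with a very strong acceptor, and ring A is aromatic throughout. A later vinylsilane-terminated closure onto Cc would place the Ce=Cf double bond without ambiguity. That is better than the chosen plan, whose step 10 depends on the regioselectivity of a kinetic enolate.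
- Weak points: A4 is a long linear assembly (two different ortho side chains, a fully substituted nitroalkene, a β-methoxy enone). Such nitroalkenes add slowly at the substituted carbon and isomerise to allyl nitro compounds. Ca is controlled only through the benzylic silyloxy centre, which is later ionised. A Nef-type conversion must then work on a hindered secondary nitro group beside a quaternary carbon, and the cationic closure of ring C must succeed next to the prenyl group, a competing nucleophile.
- Comparison: the chosen plan answers the better alkene regiocontrol with a key-step precursor made in six steps from bulk chemicals and with the absence of any cationic step while the prenyl group is present.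

**Alternative 3: lactone Ireland–Claisen contraction.**
- Cut: Ca–Cc.
- Forward step: the silyl ketene acetal of the δ-lactone A6 rearranges through a ring-enforced boat transition state, breaking the tertiary allylic C–O bond and giving the cyclohexene acid A7.
- Merits: a sigmatropic step with predictable transfer of configuration sets Ca, Cc and the methyl-bearing alkene at once, and handles for B1 (acid), B4 (dithiane) and the Cb–arene bond (aryl bromide) are in place. Its stereochemical reliability is higher than that of the new double Michael reaction.
- Weak points: A7 contains neither ring D nor ring B and Cb is still a CH. Left to do are the quaternising intramolecular arylation that closes the strained bicycle and a two-carbon annulation between two neopentylic carbonyl carbons. A6 itself needs a tertiary allylic ester oxygen, which is prone to ionisation, and three controlled stereo-elements.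
- Comparison: after the chosen key step every carbon of the target except the methyl group is in place and every ring is closed, which this road reaches only many steps after its key step.

Key step: step 7

Remark on the chemistry: the configurations drawn at the carbinol carbons B1 and B4 (both oxygens cis to the prenyl group) and at the two ring-A methine carbons of 15 (cis, endo) are the expected ones; all four centres are destroyed later, so the route does not depend on them.

## Route

Step 1
Reactants: 1 cyclohexane-1,3-dione; 2 prenyl bromide (1-bromo-3-methylbut-2-ene)
Product: 3 2-(3-methylbut-2-en-1-yl)cyclohexane-1,3-dione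
Conditions: aq. KOH, 0 °C → rt
Reagents that add atoms: none
Why: C-alkylation of the dione enolate by an allylic bromide; in water the hydrogen-bonded enolate oxygens are poor nucleophiles, which favours reaction at carbon. No stereocentre is formed.

Step 2
Reactants: 3 2-(3-methylbut-2-en-1-yl)cyclohexane-1,3-dione; 4 methyl vinyl ketone
Product: 6 (8aR)-8a-(3-methylbut-2-en-1-yl)-3,4,8,8a-tetrahydronaphthalene-1,6(2H,7H)-dione, via triketone 5 (not isolated)
Conditions: Et3N (cat.), neat, rt; then L-phenylalanine, (1S)-(+)-10-camphorsulfonic acid, DMF, 30 → 70 °C
Reagents that add atoms: none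
Why: Robinson annulation: Michael addition gives 5, and the amino-acid enamine of the side-chain ketone attacks one of the two enantiotopic ring carbonyls (asymmetric intramolecular aldol condensation). The L-amino acid sets Ca in the sense established for this annulation; the descriptor is R only because prenyl outranks the ring methylene.

Step 3
Reactants: 6 (8aR)-bicyclic enedione
Product: 7 (4aR,5S)-5-hydroxy-4a-(3-methylbut-2-en-1-yl)-4,4a,5,6,7,8-hexahydronaphthalen-2(3H)-one
Conditions: NaBH4 (0.3 equiv), EtOH, −10 °C
Reagents that add atoms: none
Why: Chemoselective hydride reduction of the saturated ketone in the presence of the less electrophilic enone. Hydride enters axially from the face opposite the prenyl group and gives the equatorial alcohol cis to prenyl at B1.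

Step 4
Reactants: 7 hydroxy enone
Product: 9 (4aR,5S,8R)-5,8-dihydroxy-4a-(3-methylbut-2-en-1-yl)-4,4a,5,6,7,8-hexahydronaphthalen-2(3H)-one, via bis-silyl dienol ether 8 (not isolated)
Conditions: TMSOTf, Et3N, CH2Cl2, 0 °C; pentane filtration; then DMDO (1.0 equiv), acetone/CH2Cl2, −78 °C; then aq. citric acid, THF, 0 °C
Reagents that add atoms: dimethyldioxirane, CC1(C)OO1
Why: Vinylogous Rubottom oxidation: soft enolisation gives the through-conjugated silyl dienol ether, whose terminus B4 takes up oxygen from the electrophilic dioxirane far faster than the isolated prenyl alkene; the acid work-up collapses the adduct to the γ-hydroxy enone and frees the B1 hydroxyl. Attack at B4 is expected on the axial face cis to the prenyl group, as in the oxidation of steroidal 3,5-dienol ethers; the centre later becomes a carbonyl carbon, so either epimer serves.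

Step 5
Reactants: 9 dihydroxy enone
Product: 10 bis(tert-butyldimethylsilyl) ether of 9
Conditions: TBSOTf, 2,6-lutidine, CH2Cl2, −78 → 0 °C
Reagents that add atoms: tert-butyldimethylsilyl triflate, CC(C)(C)[Si](C)(C)OS(=O)(=O)C(F)(F)F
Why: Silylation of two hindered secondary alcohols (one neopentylic, one axial) with the silyl triflate; the weak pyridine base does not enolise the enone. No stereocentre changes.

Step 6
Reactants: 10 bis(silyloxy) enone
Product: 12 5,8-bis(tert-butyldimethylsilyloxy)-4a-(3-methylbut-2-en-1-yl)-5,6,7,8-tetrahydronaphthalen-2(4aH)-one, via silyl dienol ether 11 (not isolated)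
Conditions: LiN(iPr)2, THF, −78 °C; Me3SiCl; then Pd(OAc)2, MeCN, rt
Reagents that add atoms: none
Why: Saegusa–Ito oxidation: kinetic deprotonation at Cf gives the cross-conjugated dienolate, and palladium acetate converts its silyl ether into the Cf=Cc double bond by β-hydride elimination. No stereocentre is touched.

Step 7
Reactants: 12 cross-conjugated dienone; 13 cyclohexane-1,4-dione
Product: 15 cage triketone (ring A as a cis-fused endo cyclohexane-1,4-dione; ketone at Ce; silyloxy groups at B1 and B4), via mono-adduct 14 (not isolated)
Conditions: 13 (3 equiv), KOtBu (0.3 equiv), tBuOH/THF, degassed, 0 °C → rt; AcOH quench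
Reagents that add atoms: none
Why: Proposed new method: the potassium enolate of 13, maintained by catalytic KOtBu in a protic medium, adds to Cc, the unsubstituted β-carbon of the dienone, and the resulting dienolate is protonated at Cf so that mono-adduct 14 regains the Cb=Cd enone; enolisation of the second ring-A ketone towards the carbon next to the newly bonded one then lets that carbon add to Cb in a 5-(enolexo)-exo-trig Michael closure that forms ring D and makes Cb quaternary. The closest known reaction type is the double Michael annulation of ketones and 1,3-dicarbonyl compounds onto cross-conjugated dienones, which uses the two α-carbons of one carbonyl and gives bicyclo[3.3.1]nonanones; the use of the adjacent α-carbons of a 1,4-dione to give a bicyclo[3.2.1]octanone has not been shown. Cc is set by attack on the dienone face opposite the pseudo-axial prenyl group on Ca, as in conjugate additions to angularly substituted bicyclic cyclohexadienones. Cb is then forced, because the tether from Cc reaches only that same face, which leaves ring B trans-fused to ring C and B1 over ring A as in the target. The two ring-A methine centres are epimerisable α-carbons, are expected cis and endo (turned away from B1) and are erased in step 8. Two selectivities are needed: Cc before Cb, secured by the full substitution of Cb, which only an intramolecular nucleophile can reach; and the five-membered closure over the six-membered closure through the other α-carbon, secured by B1 on Ca, which would be pressed into the third ring of the alternative bicyclo[3.3.1] cage. Catalytic base, a proton-shuttling solvent and exclusion of oxygen keep the dienone away from acid (dienone–phenol rearrangement) and the dione away from autoxidation; the equatorial hydrogen at B4 and the absence of an axial substituent at B1 keep γ-deprotonation slow and the face of Cb open.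

Step 8
Reactants: 15 cage triketone
Product: 16 cage quinone (ring A as 1,4-benzoquinone; ketone at Ce)
Conditions: DDQ (2.2 equiv), 1,4-dioxane, rt → 60 °C
Reagents that add atoms: none
Why: Quinone-mediated dehydrogenation of the 1,4-dione through its enols gives the hydroquinone, which the second equivalent oxidises to the quinone. The ketone at Ce cannot be dehydrogenated, since Cb has no hydrogen and Cc is a bridgehead.

Step 9
Reactants: 16 cage quinone
Product: 18 cage ketone with ring A as 1,4-dimethoxybenzene, via hydroquinone 17 (not isolated)
Conditions: Na2S2O4, Bu4NBr, THF/H2O, rt; then KOH, Me2SO4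
Reagents that add atoms: dimethyl sulfate, COS(=O)(=O)OC
Why: Reductive methylation of a quinone: dithionite gives the hydroquinone, which is O-methylated under phase transfer while excess dithionite keeps air oxidation away.

Step 10
Reactants: 18 dimethoxyarene ketone
Product: 19 enol triflate (Ce–OTf; double bond Ce=Cf)
Conditions: KN(SiMe3)2, THF, −78 °C; then PhNTf2
Reagents that add atoms: N-phenylbis(trifluoromethanesulfonimide), O=S(=O)(N(c1ccccc1)S(=O)(=O)C(F)(F)F)C(F)(F)F
Why: Kinetic enolate formation and O-triflation; the bulky amide removes a proton from Cf, beside the methine Cc, and not from the neopentylic Cd beside the quaternary Cb, as for cyclohexanones with one quaternary β-carbon.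

Step 11
Reactants: 19 enol triflate
Product: 20 methyl alkene (Ce–CH3; Ce=Cf)
Conditions: MeMgBr, Fe(acac)3 (5 mol%), THF/NMP, −30 → 0 °C
Reagents that add atoms: methylmagnesium bromide, C[Mg]Br
Why: Iron-catalysed Kumada-type cross-coupling of an alkenyl triflate with a methyl Grignard reagent; the double bond stays where the triflate fixed it, and no carbonyl group is present.

Step 12
Reactants: 20 bis(silyl ether)
Product: 21 diol (B1–OH, B4–OH)
Conditions: Bu4NF, THF, rt → 50 °C
Reagents that add atoms: none
Why: Fluoride cleavage of both silyl ethers; the aryl methyl ethers and both alkenes are inert.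

Step 13
Reactants: 21 diol
Product: 23 O,O′-dimethyl ether of the target, via diketone 22 (not isolated)
Conditions: IBX (6 equiv), DMSO, rt → 75 °C
Reagents that add atoms: none
Why: IBX oxidises both secondary alcohols and, at the higher temperature, dehydrogenates the ketone α,β (known one-pot alcohol-to-enone oxidation). Only B2 and B3 carry enolisable hydrogens, so the enedione is the sole possible product and cannot be oxidised further.

Step 14
Reactants: 23 dimethyl ether
Product: 25 target, via quinone 24 (not isolated)
Conditions: (NH4)2Ce(NO3)6, MeCN/H2O, 0 °C; then aq. Na2S2O4, EtOAc, rt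
Reagents that add atoms: water, O
Why: Oxidative demethylation of the 1,4-dimethoxyarene (water supplies the quinone oxygens, methanol leaves), then dithionite reduction of the benzoquinone. The benzoquinone is reduced far more easily than the ring-B enedione, and no acid strong enough to touch the prenyl group is used.

## Compound list

1 | cyclohexane-1,3-dione | O=C1CCCC(=O)C1 | starting material
2 | prenyl bromide (1-bromo-3-methylbut-2-ene) | CC(C)=CCBr | starting material
3 | 2-(3-methylbut-2-en-1-yl)cyclohexane-1,3-dione | CC(C)=CCC1C(=O)CCCC1=O | intermediate
4 | methyl vinyl ketone (but-3-en-2-one) | CC(=O)C=C | starting material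
5 | 2-(3-methylbut-2-en-1-yl)-2-(3-oxobutyl)cyclohexane-1,3-dione | CC(=O)CCC1(CC=C(C)C)C(=O)CCCC1=O | intermediate (not isolated)
6 | (8aR)-8a-(3-methylbut-2-en-1-yl)-3,4,8,8a-tetrahydronaphthalene-1,6(2H,7H)-dione | CC(C)=CC[C@]12CCC(=O)C=C1CCCC2=O | intermediate
7 | (4aR,5S)-5-hydroxy-4a-(3-methylbut-2-en-1-yl)-4,4a,5,6,7,8-hexahydronaphthalen-2(3H)-one (hydroxyl cis to prenyl) | CC(C)=CC[C@]12CCC(=O)C=C1CCC[C@@H]2O | intermediate
8 | trimethylsilyl ether of 7 held as the extended trimethylsilyl dienol ether (double bonds Ce=Cd and Cb=B4) | CC(C)=CC[C@]12CCC(O[Si](C)(C)C)=CC1=CCC[C@@H]2O[Si](C)(C)C | intermediate (not isolated)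
9 | (4aR,5S,8R)-5,8-dihydroxy-4a-(3-methylbut-2-en-1-yl)-4,4a,5,6,7,8-hexahydronaphthalen-2(3H)-one (both hydroxyls cis to prenyl) | CC(C)=CC[C@]12CCC(=O)C=C1[C@H](O)CC[C@@H]2O | intermediate
10 | bis(tert-butyldimethylsilyl) ether of 9 | CC(C)=CC[C@]12CCC(=O)C=C1[C@H](O[Si](C)(C)C(C)(C)C)CC[C@@H]2O[Si](C)(C)C(C)(C)C | intermediate
11 | cross-conjugated trimethylsilyl dienol ether of 10 (double bonds Cf=Ce and Cd=Cb) | CC(C)=CC[C@]12CC=C(O[Si](C)(C)C)C=C1[C@H](O[Si](C)(C)C(C)(C)C)CC[C@@H]2O[Si](C)(C)C(C)(C)C | intermediate (not isolated)
12 | 5,8-bis(tert-butyldimethylsilyloxy)-4a-(3-methylbut-2-en-1-yl)-5,6,7,8-tetrahydronaphthalen-2(4aH)-one, stereocentres as in 10 | CC(C)=CC[C@]12C=CC(=O)C=C1[C@H](O[Si](C)(C)C(C)(C)C)CC[C@@H]2O[Si](C)(C)C(C)(C)C | intermediate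
13 | cyclohexane-1,4-dione | O=C1CCC(=O)CC1 | starting material
14 | mono-adduct: the enone with a 2,5-dioxocyclohexyl group on Cc trans to prenyl (either configuration at the attachment carbon of the dione) | CC(C)=CC[C@]12[C@H](CC(=O)C=C1[C@H](O[Si](C)(C)C(C)(C)C)CC[C@@H]2O[Si](C)(C)C(C)(C)C)C1CC(=O)CCC1=O | intermediate (not isolated)
15 | cage triketone: ring A as cis-fused, endo cyclohexane-1,4-dione; ketone at Ce; silyloxy groups at B1 and B4; Ca, Cb, Cc as in 25 | CC(C)=CC[C@@]12[C@@H](O[Si](C)(C)C(C)(C)C)CC[C@@H](O[Si](C)(C)C(C)(C)C)[C@@]14CC(=O)C[C@@H]2[C@@H]2C(=O)CCC(=O)[C@@H]24 | intermediate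
16 | cage quinone: as 15 with ring A a 1,4-benzoquinone | CC(C)=CC[C@@]12[C@@H](O[Si](C)(C)C(C)(C)C)CC[C@@H](O[Si](C)(C)C(C)(C)C)[C@@]14CC(=O)C[C@@H]2C2=C4C(=O)C=CC2=O | intermediate
17 | cage hydroquinone: as 16 with ring A reduced | CC(C)=CC[C@@]12[C@@H](O[Si](C)(C)C(C)(C)C)CC[C@@H](O[Si](C)(C)C(C)(C)C)[C@@]14CC(=O)C[C@@H]2c2c(O)ccc(O)c24 | intermediate (not isolated)
18 | cage ketone with ring A as 1,4-dimethoxybenzene | CC(C)=CC[C@@]12[C@@H](O[Si](C)(C)C(C)(C)C)CC[C@@H](O[Si](C)(C)C(C)(C)C)[C@@]14CC(=O)C[C@@H]2c2c(OC)ccc(OC)c24 | intermediate
19 | enol triflate of 18 (Ce–OTf, double bond Ce=Cf) | CC(C)=CC[C@@]12[C@@H](O[Si](C)(C)C(C)(C)C)CC[C@@H](O[Si](C)(C)C(C)(C)C)[C@@]14CC(OS(=O)(=O)C(F)(F)F)=C[C@@H]2c2c(OC)ccc(OC)c24 | intermediate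
20 | methyl alkene (Ce–CH3, Ce=Cf) with ring B as bis(silyl ether) | CC(C)=CC[C@@]12[C@@H](O[Si](C)(C)C(C)(C)C)CC[C@@H](O[Si](C)(C)C(C)(C)C)[C@@]14CC(C)=C[C@@H]2c2c(OC)ccc(OC)c24 | intermediate
21 | diol (B1–OH and B4–OH, both cis to prenyl) | CC(C)=CC[C@@]12[C@@H](O)CC[C@@H](O)[C@@]14CC(C)=C[C@@H]2c2c(OC)ccc(OC)c24 | intermediate
22 | ring-B 1,4-diketone | CC(C)=CC[C@@]12C(=O)CCC(=O)[C@@]14CC(C)=C[C@@H]2c2c(OC)ccc(OC)c24 | intermediate (not isolated)
23 | O,O′-dimethyl ether of the target | CC(C)=CC[C@@]12C(=O)C=CC(=O)[C@@]14CC(C)=C[C@@H]2c2c(OC)ccc(OC)c24 | intermediate
24 | quinone corresponding to the target | CC(C)=CC[C@@]12C(=O)C=CC(=O)[C@@]14CC(C)=C[C@@H]2C2=C4C(=O)C=CC2=O | intermediate (not isolated)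
25 | CNP0166383.1 | CC(C)=CC[C@@]12C(=O)C=CC(=O)[C@@]13CC(C)=C[C@@H]2c1c(O)ccc(O)c13 | target

## Step count and least certain steps

Total step count: 14. Longest linear sequence: 14 steps (1 → 25); compounds 2, 4 and 13 enter as purchased reagents.

**Step 7 (proposed new method).**
- What may go wrong: the intermolecular first addition at the neopentylic Cc may be slow enough that self-condensation of the dione and γ-deprotonation with isomerisation of the dienone take over. In the second stage, closure through the other α-carbon (six-membered mode) or reversal by retro-Michael cleavage may compete with formation of the quaternary centre.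
- Fallback, from 12 back to the route at 18 (replacing steps 7–9), using known reaction types only: 2,3-dibromo-1,4-dimethoxybenzene F1 undergoes bromine–magnesium exchange (iPrMgCl·LiCl, THF, −20 °C) to (2-bromo-3,6-dimethoxyphenyl)magnesium chloride F2. Transmetallated with CuBr·SMe2, F2 adds 1,4 to Cc of 12 on the face opposite the prenyl group (aryl cuprate addition to a cyclohexadienone) and gives, after protonation, the 3-aryl enone F3. Bu3SnH and AIBN in benzene at 80 °C then generate the aryl radical, which closes 5-exo-trig onto the enone β-carbon Cb and delivers 18 directly. The hindered aryl nucleophile is the weak point of this fallback; the radical closure is insensitive to the congestion at Cb.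

**Step 4.**
- What may go wrong: oxygen transfer to the prenyl double bond (over-oxidation) or to Cd in place of B4, because the discrimination rests only on relative nucleophilicity.
- Fallback, from 7 back to 9, using radical instead of electrophilic oxygenation: 7 is deconjugated (excess KOtBu, tBuOH, then kinetic protonation with cold aqueous acetic acid) to the β,γ-unsaturated hydroxy ketone F4. Its doubly activated B4–H is autoxidised by O2 to the γ-hydroperoxy enone F5, as known for steroidal 5-en-3-ones, and PPh3 reduces F5 to 9. A trisubstituted alkene is inert to ground-state oxygen under these conditions.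

**Step 10.**
- What may go wrong: competing deprotonation at Cd, which after coupling would give the double-bond regioisomer.
- Fallback, from 18 back to 20 (replacing steps 10 and 11) by a Shapiro reaction: 18 is condensed with 2,4,6-triisopropylbenzenesulfonohydrazide to the hydrazone F6, in which the sulfonamide nitrogen turns away from the congested Cd side. Two equivalents of n-BuLi (THF, −78 → 0 °C) deprotonate Cf syn to that nitrogen and give, after loss of sulfinate and nitrogen, the vinyllithium F7, which MeI methylates to 20.

**Step 13.**
- What may go wrong: the dehydrogenation may stop at the diketone or, at the temperature it needs, be accompanied by oxidative attack on the electron-rich arene.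
- Fallback, from 21 back to 23 in separate operations: Dess–Martin periodinane gives the diketone 22, which is now isolated. TMSOTf and Et3N convert it into the bis(trimethylsilyl) dienol ether F8 (a 1,4-disilyloxy-1,3-diene), and Pd(OAc)2 in MeCN oxidises F8 to 23 at room temperature.

## Further compounds

F1 | step 7 | 2,3-dibromo-1,4-dimethoxybenzene | COc1ccc(OC)c(Br)c1Br
F2 | step 7 | (2-bromo-3,6-dimethoxyphenyl)magnesium chloride | COc1ccc(OC)c([Mg]Cl)c1Br
F3 | step 7 | enone carrying a 2-bromo-3,6-dimethoxyphenyl group on Cc, trans to prenyl | CC(C)=CC[C@]12[C@H](CC(=O)C=C1[C@H](O[Si](C)(C)C(C)(C)C)CC[C@@H]2O[Si](C)(C)C(C)(C)C)c1c(OC)ccc(OC)c1Br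
F4 | step 4 | β,γ-unsaturated hydroxy ketone (double bond Cb=B4) | CC(C)=CC[C@]12CCC(=O)CC1=CCC[C@@H]2O
F5 | step 4 | γ-hydroperoxy enone (hydroperoxide at B4, cis to prenyl) | CC(C)=CC[C@]12CCC(=O)C=C1[C@H](OO)CC[C@@H]2O
F6 | step 10 | 2,4,6-triisopropylbenzenesulfonylhydrazone of 18 | CC(C)=CC[C@@]12[C@@H](O[Si](C)(C)C(C)(C)C)CC[C@@H](O[Si](C)(C)C(C)(C)C)[C@@]14CC(=NNS(=O)(=O)c5c(C(C)C)cc(C(C)C)cc5C(C)C)C[C@@H]2c2c(OC)ccc(OC)c24
F7 | step 10 | vinyllithium (Ce–Li, double bond Ce=Cf) | CC(C)=CC[C@@]12[C@@H](O[Si](C)(C)C(C)(C)C)CC[C@@H](O[Si](C)(C)C(C)(C)C)[C@@]14CC([Li])=C[C@@H]2c2c(OC)ccc(OC)c24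
F8 | step 13 | bis(trimethylsilyl) dienol ether of 22 | CC(C)=CC[C@@]12C(O[Si](C)(C)C)=CC=C(O[Si](C)(C)C)[C@@]14CC(C)=C[C@@H]2c2c(OC)ccc(OC)c24
A1 | alternative 1 | 4,7-dimethoxy-2-(3-methylbut-2-en-1-yl)-1H-inden-1-one | CC(C)=CCC1=Cc2c(OC)ccc(OC)c2C1=O
A2 | alternative 1 | (1E,3E)-buta-1,3-diene-1,4-diyl diacetate | CC(=O)O/C=C/C=C/OC(C)=O
A3 | alternative 1 | endo Diels–Alder adduct: cis-fused hydrofluorenone with allylic diacetate in ring B | CC(C)=CC[C@@]12[C@H](OC(C)=O)C=C[C@H](OC(C)=O)[C@@H]1c1c(OC)ccc(OC)c1C2=O
A4 | alternative 2 | open precursor: α-prenyl β-methoxy enone with benzylic silyl ether and aryl-bound nitroalkene (Ca epimerisable) | CC(C)=CCC(C(=O)/C=C/OC)[C@@H](O[Si](C)(C)C(C)(C)C)c1c(OC)ccc(OC)c1C(C\C(C)=C/[Si](C)(C)C)=C[N+](=O)[O-]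
A5 | alternative 2 | cis-fused tricycle with quaternary Ca and Cb, enone and nitro group in ring B | CC(C)=CC[C@@]12C(=O)C=C[C@H]([N+](=O)[O-])[C@]1(C\C(C)=C/[Si](C)(C)C)c1c(OC)ccc(OC)c1[C@@H]2O[Si](C)(C)C(C)(C)C
A6 | alternative 3 | δ-lactone with tertiary allylic ester oxygen, dithianyl group trans to the styryl group (α-carbon epimerisable) | CC(C)=CCC1C(=O)O[C@](C)(/C=C/c2c(OC)ccc(OC)c2Br)C[C@H]1C1SCCCS1
A7 | alternative 3 | cyclohexene acid with quaternary Ca, aryl-bearing Cc and the methyl alkene | OC(=O)[C@]1(CC=C(C)C)[C@H](C2SCCCS2)CC(C)=C[C@@H]1c1c(OC)ccc(OC)c1Br
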